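## Retrosynthetic overview

1. Target 14 ⇒ 7-O-benzyl sulfonic acid 13 (O-debenzylation last). The C6–S bond comes from 6-iodoflavone 9 by Pd C–S coupling, with sulfur raised stepwise: sulfide 10 → sulfone 11 → sulfinate 12 → sulfonic acid 13.
2. 9 ⇒ 7-O-benzylacacetin 8 by iodination ortho to the chelated 5-OH, which fixes C6 over C8; 8 ⇒ 5,7-di-O-benzyl flavone 7 by chelation-controlled 5-O-debenzylation.
3. Ring C is the only ring formed (rings A and B are bought): 7 ⇒ 2'-hydroxychalcone 5 by oxidative cyclisation (O1–C2 bond).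
4. Key C–C disconnection: the Cα–Cβ bond of chalcone 5 ⇒ Claisen–Schmidt aldol condensation of acetophenone 2 with 4-methoxybenzaldehyde 3; 2 comes from 2,4,6-trihydroxyacetophenone 1.

Assumption: the target has no stereocentre, so no configuration has to be set; the only stereo-element on the route is the E-alkene of chalcone 5, and intermediates 4 and 6 are racemic and transient.

## Route

Step 1
Reactants: 1 2,4,6-trihydroxyacetophenone
Product: 2 1-[2,4-bis(benzyloxy)-6-hydroxyphenyl]ethan-1-one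
Conditions: BnBr (2.1 equiv), K2CO3 (2.2 equiv), DMF, rt
Reagents that add atoms: benzyl bromide, BrCc1ccccc1
Why: Williamson ether synthesis in which the OH hydrogen-bonded to the acetyl C=O is the least nucleophilic, so two equivalents of BnBr alkylate the 4-OH and one ortho OH and leave the chelated ortho OH free.

Step 2
Reactants: 2 1-[2,4-bis(benzyloxy)-6-hydroxyphenyl]ethan-1-one; 3 4-methoxybenzaldehyde
Product: 5 (E)-1-[2,4-bis(benzyloxy)-6-hydroxyphenyl]-3-(4-methoxyphenyl)prop-2-en-1-one, via β-hydroxy ketone aldol adduct 4 (not isolated)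
Conditions: 3 (1.2 equiv), 50% aq KOH, EtOH, rt, 48 h; then dilute HCl
Reagents that add atoms: none
Why: Claisen–Schmidt crossed aldol condensation of a methyl ketone enolate with a non-enolisable aldehyde, where E1cB dehydration of the aldol gives the conjugated E-alkene and leaves no stereocentre.

Step 3
Reactants: 5 (E)-1-[2,4-bis(benzyloxy)-6-hydroxyphenyl]-3-(4-methoxyphenyl)prop-2-en-1-one
Product: 7 di-O-benzylacacetin (5,7-bis(benzyloxy)-2-(4-methoxyphenyl)-4H-chromen-4-one), via racemic flavanone 6 (not isolated)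
Conditions: I2 (10 mol%), DMSO, 130 °C
Reagents that add atoms: none
Why: I2/DMSO oxidative cyclisation, in which intramolecular oxa-Michael addition of the 2'-OH gives the flavanone, α-iodination and HI loss give the flavone, and DMSO reoxidises HI; benzyl ethers tolerate these conditions.

Step 4
Reactants: 7 5,7-bis(benzyloxy)-2-(4-methoxyphenyl)-4H-chromen-4-one
Product: 8 7-(benzyloxy)-5-hydroxy-2-(4-methoxyphenyl)-4H-chromen-4-one
Conditions: BCl3 (1.1 equiv), CH2Cl2, −78 °C; then H2O
Reagents that add atoms: none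
Why: Chelation-controlled Lewis-acid ether cleavage, in which boron bridges the C4 carbonyl and O5 so only the peri benzyl ether is cleaved while the unchelated 7-OBn and 4'-OMe survive at −78 °C with one equivalent.

Step 5
Reactants: 8 7-(benzyloxy)-5-hydroxy-2-(4-methoxyphenyl)-4H-chromen-4-one
Product: 9 7-(benzyloxy)-5-hydroxy-6-iodo-2-(4-methoxyphenyl)-4H-chromen-4-one
Conditions: BnMe3N+ ICl2− (1.1 equiv), CaCO3, CH2Cl2–MeOH (5:2), rt
Reagents that add atoms: benzyltrimethylammonium dichloroiodate, C[N+](C)(C)Cc1ccccc1.Cl[I-]Cl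
Why: Electrophilic aromatic iodination, which in 5-hydroxy-7-alkoxyflavones goes ortho to the free chelated 5-OH (C6) rather than to C8 or the anisyl ring, with CaCO3 buffering the HCl.

Step 6
Reactants: 9 7-(benzyloxy)-5-hydroxy-6-iodo-2-(4-methoxyphenyl)-4H-chromen-4-one
Product: 10 methyl 3-{[7-(benzyloxy)-5-hydroxy-2-(4-methoxyphenyl)-4-oxo-4H-chromen-6-yl]sulfanyl}propanoate
Conditions: HS(CH2)2CO2Me (1.2 equiv), Pd2(dba)3 (2.5 mol%), Xantphos (5 mol%), iPr2NEt (2 equiv), 1,4-dioxane, 100 °C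
Reagents that add atoms: methyl 3-sulfanylpropanoate, COC(=O)CCS
Why: Migita-type Pd-catalysed C–S cross-coupling, where the wide-bite-angle ligand handles the hindered electron-rich aryl iodide and the weak amine base leaves the ester and the chelated phenol untouched.

Step 7
Reactants: 10 methyl 3-{[7-(benzyloxy)-5-hydroxy-2-(4-methoxyphenyl)-4-oxo-4H-chromen-6-yl]sulfanyl}propanoate
Product: 11 methyl 3-{[7-(benzyloxy)-5-hydroxy-2-(4-methoxyphenyl)-4-oxo-4H-chromen-6-yl]sulfonyl}propanoate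
Conditions: mCPBA (2.5 equiv), CH2Cl2, 0 °C to rt; aq Na2SO3/NaHCO3 wash
Reagents that add atoms: 3-chloroperoxybenzoic acid, OOC(=O)c1cccc(Cl)c1
Why: Peracid oxidation of sulfide to sulfone is fast at sulfur, whereas the electron-poor flavone C2=C3 and the chelated phenol are not attacked.

Step 8
Reactants: 11 methyl 3-{[7-(benzyloxy)-5-hydroxy-2-(4-methoxyphenyl)-4-oxo-4H-chromen-6-yl]sulfonyl}propanoate
Product: 13 7-(benzyloxy)-5-hydroxy-2-(4-methoxyphenyl)-4-oxo-4H-chromene-6-sulfonic acid, via sodium arenesulfinate 12 (not isolated)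
Conditions: NaOMe (3 equiv), THF–MeOH, 0 °C to rt; then aq HCl to pH 8, 30% H2O2, rt; then 1 M HCl, reverse-phase isolation
Reagents that add atoms: hydrogen peroxide, OO; sodium methoxide, [Na+].[O-]C (supplies only the Na+ of 12)
Why: Base-induced retro-Michael (E1cB) fragmentation of the β-sulfonyl ester releases the arenesulfinate, which H2O2 oxidises from S(IV) to the sulfonate before mild acidification gives the sulfonic acid.

Step 9
Reactants: 13 7-(benzyloxy)-5-hydroxy-2-(4-methoxyphenyl)-4-oxo-4H-chromene-6-sulfonic acid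
Product: 14 niruriflavone (5,7-dihydroxy-2-(4-methoxyphenyl)-4-oxo-4H-chromene-6-sulfonic acid)
Conditions: H2 (1 atm), 10% Pd/C, MeOH–THF, rt, stopped at full conversion
Reagents that add atoms: none
Why: Catalytic hydrogenolysis of the benzyl aryl ether, in which the S(VI) sulfonic acid does not poison palladium and the aryl methyl ether and flavone core are inert at 1 atm and rt.

## Compound list

1 | 2,4,6-trihydroxyacetophenone | CC(=O)c1c(O)cc(O)cc1O | starting material
2 | 1-[2,4-bis(benzyloxy)-6-hydroxyphenyl]ethan-1-one | CC(=O)c1c(O)cc(OCc2ccccc2)cc1OCc1ccccc1 | intermediate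
3 | 4-methoxybenzaldehyde | COc1ccc(C=O)cc1 | starting material
4 | 1-[2,4-bis(benzyloxy)-6-hydroxyphenyl]-3-hydroxy-3-(4-methoxyphenyl)propan-1-one (racemic aldol adduct, not isolated) | COc1ccc(C(O)CC(=O)c2c(O)cc(OCc3ccccc3)cc2OCc2ccccc2)cc1 | intermediate
5 | (E)-1-[2,4-bis(benzyloxy)-6-hydroxyphenyl]-3-(4-methoxyphenyl)prop-2-en-1-one | COc1ccc(/C=C/C(=O)c2c(O)cc(OCc3ccccc3)cc2OCc2ccccc2)cc1 | intermediate
6 | 5,7-bis(benzyloxy)-2-(4-methoxyphenyl)chroman-4-one (racemic flavanone, not isolated) | COc1ccc(C2CC(=O)c3c(OCc4ccccc4)cc(OCc4ccccc4)cc3O2)cc1 | intermediate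
7 | 5,7-bis(benzyloxy)-2-(4-methoxyphenyl)-4H-chromen-4-one | COc1ccc(-c2cc(=O)c3c(OCc4ccccc4)cc(OCc4ccccc4)cc3o2)cc1 | intermediate
8 | 7-(benzyloxy)-5-hydroxy-2-(4-methoxyphenyl)-4H-chromen-4-one | COc1ccc(-c2cc(=O)c3c(O)cc(OCc4ccccc4)cc3o2)cc1 | intermediate
9 | 7-(benzyloxy)-5-hydroxy-6-iodo-2-(4-methoxyphenyl)-4H-chromen-4-one | COc1ccc(-c2cc(=O)c3c(O)c(I)c(OCc4ccccc4)cc3o2)cc1 | intermediate
10 | methyl 3-{[7-(benzyloxy)-5-hydroxy-2-(4-methoxyphenyl)-4-oxo-4H-chromen-6-yl]sulfanyl}propanoate | COc1ccc(-c2cc(=O)c3c(O)c(SCCC(=O)OC)c(OCc4ccccc4)cc3o2)cc1 | intermediate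
11 | methyl 3-{[7-(benzyloxy)-5-hydroxy-2-(4-methoxyphenyl)-4-oxo-4H-chromen-6-yl]sulfonyl}propanoate | COc1ccc(-c2cc(=O)c3c(O)c(S(=O)(=O)CCC(=O)OC)c(OCc4ccccc4)cc3o2)cc1 | intermediate
12 | sodium 7-(benzyloxy)-5-hydroxy-2-(4-methoxyphenyl)-4-oxo-4H-chromene-6-sulfinate (not isolated) | COc1ccc(-c2cc(=O)c3c(O)c(S(=O)[O-])c(OCc4ccccc4)cc3o2)cc1.[Na+] | intermediate
13 | 7-(benzyloxy)-5-hydroxy-2-(4-methoxyphenyl)-4-oxo-4H-chromene-6-sulfonic acid | COc1ccc(-c2cc(=O)c3c(O)c(S(=O)(=O)O)c(OCc4ccccc4)cc3o2)cc1 | intermediate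
14 | niruriflavone, 5,7-dihydroxy-2-(4-methoxyphenyl)-4-oxo-4H-chromene-6-sulfonic acid | COc1ccc(-c2cc(=O)c3c(O)c(S(=O)(=O)O)c(O)cc3o2)cc1 | target

## Summary and fallbacks

Total step count: 9. Longest linear sequence: 9 steps (1 → 14); aldehyde 3 is bought.

The three steps most likely to fail:

Step 4 (selective 5-O-debenzylation; the risk is loss of the 7-O-benzyl group as well, or ring C-benzylation). The fallback sets out from 7 and comes back at 8. Both benzyl ethers of 7 are removed by hydrogenolysis (H2, Pd/C, THF–MeOH) to give acacetin F1. The more acidic, non-chelated 7-OH of F1 is then benzylated alone (BnBr 1.05 equiv, K2CO3, acetone, reflux), which gives 8. Selectivity then rests on phenol acidity rather than on Lewis-acid chelation.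

Step 6 (Pd C–S coupling at an iodide flanked by OH and OBn; the risk is slow coupling or hydrodeiodination). The fallback sets out from 9 and comes back at 13, bypassing 10, 11 and 12. Sulfur is introduced directly at the S(IV) level by Pd-catalysed SO2 insertion (Pd(OAc)2, PAd2nBu, DABSO, Et3N, iPrOH, 75 °C), giving triethylammonium 7-(benzyloxy)-5-hydroxy-2-(4-methoxyphenyl)-4-oxo-4H-chromene-6-sulfinate F2. A cold acidic extraction removes iodide, which H2O2 would otherwise turn into an iodinating agent. Oxidation with 30% H2O2 in MeOH then gives 13.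

Step 9 (hydrogenolysis; the risk is over-reduction of C2=C3 to the flavanone or a sluggish catalyst). The fallback sets out from 11 and comes back at 14. It removes the benzyl group by Lewis acid while the compound is still neutral and soluble in CH2Cl2, so no hydrogenation is needed. BCl3 with pentamethylbenzene (CH2Cl2, −78 to −20 °C) gives methyl 3-{[5,7-dihydroxy-2-(4-methoxyphenyl)-4-oxo-4H-chromen-6-yl]sulfonyl}propanoate F3. NaOMe in THF–MeOH then fragments F3 to sodium 5,7-dihydroxy-2-(4-methoxyphenyl)-4-oxo-4H-chromene-6-sulfinate F4. F4 is oxidised in the same pot with H2O2 and acidified with 1 M HCl to give 14.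

## Further compounds

F1 | step 4 | acacetin, 5,7-dihydroxy-2-(4-methoxyphenyl)-4H-chromen-4-one | COc1ccc(-c2cc(=O)c3c(O)cc(O)cc3o2)cc1
F2 | step 6 | triethylammonium 7-(benzyloxy)-5-hydroxy-2-(4-methoxyphenyl)-4-oxo-4H-chromene-6-sulfinate | COc1ccc(-c2cc(=O)c3c(O)c(S(=O)[O-])c(OCc4ccccc4)cc3o2)cc1.CC[NH+](CC)CC
F3 | step 9 | methyl 3-{[5,7-dihydroxy-2-(4-methoxyphenyl)-4-oxo-4H-chromen-6-yl]sulfonyl}propanoate | COc1ccc(-c2cc(=O)c3c(O)c(S(=O)(=O)CCC(=O)OC)c(O)cc3o2)cc1
F4 | step 9 | sodium 5,7-dihydroxy-2-(4-methoxyphenyl)-4-oxo-4H-chromene-6-sulfinate | COc1ccc(-c2cc(=O)c3c(O)c(S(=O)[O-])c(O)cc3o2)cc1.[Na+]
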